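**Retrosynthetic overview**

1. The target is a pyran (ring A: O2, C1, C3, C4, C4a, C8a) fused to a cyclohexenone (ring B: C4a, C5–C8, C8a). Two features make the key step possible: the α-ketol C6(=O)–C7(OH)(CH3) of ring B is a crossed-benzoin retron (aldehyde carbon C6 plus methyl ketone C7), and the doubly vinylogous ester O2–C3=C4–C4a=C5–C6=O is the 1,6-adduct of the C1 hydroxyl to a 2-en-4-ynal.
2. Both rings are therefore opened in one operation to a monocyclic lactol (a 5,6-dihydro-2H-pyran-2-ol, i.e. a masked δ-hydroxy ynenal whose temporary ring holds the formyl group cis to C8a) that carries the C8-silyloxy methyl ketone. In the forward direction ring A closes first (O2–C3), ring B second (C6–C7).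
3. The lactol comes from 1,2-addition of the side-chain enyne acetylide to a 3-substituted 2,3-dihydro-4H-pyran-4-one, followed by acid-mediated 1,3-transposition, which also unmasks the C7 ketone from its dimethyl ketal.
4. The pyranone comes from an Evans syn-aldol (C8a–C8), Weinreb amide, ethynyl ketone and 6-endo oxa-Michael closure.
5. The side-chain enyne comes from (2S,3S)-2-hydroxy-3-methylpentanoic acid by diynone formation, chelation-controlled methyl addition (C3′) and hydroxyl-directed trans-reduction (E-alkene).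

Key step: step 16

Remark: the locants C1–C8a and the primed side-chain locants of the target (1H-isochromen-6-one numbering; ring A = pyran, ring B = carbocycle) are used for the corresponding atoms of every intermediate. TBS = tert-butyldimethylsilyl. The five starting materials are assumed to be catalogue compounds.

**Route**

Step 1
Reactants: 1 methyl 2,2-dimethoxypropanoate
Product: 2 2,2-dimethoxypropanal
Conditions: i-Bu2AlH (1.1 equiv), CH2Cl2, −78 °C; aq. KNaC4H4O6
Reagents that add atoms: none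
Why: Partial reduction of an α,α-dialkoxy ester with i-Bu2AlH at −78 °C should stop at the aldehyde because the chelated tetrahedral aluminate survives until work-up (ester-to-aldehyde reduction).

Step 2
Reactants: 3 3-(benzyloxy)propanoic acid; 4 (S)-4-benzyloxazolidin-2-one
Product: 5 (S)-4-benzyl-3-[3-(benzyloxy)propanoyl]oxazolidin-2-one
Conditions: t-BuCOCl, Et3N, THF, −20 °C; then LiCl, 4, −20 → 23 °C
Reagents that add atoms: none
Why: Mixed-anhydride N-acylation of the Evans oxazolidinone (pivaloyl chloride/LiCl protocol) is a standard acylation.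

Step 3
Reactants: 5 acyl oxazolidinone; 2 2,2-dimethoxypropanal
Product: 6 (4S)-4-benzyl-3-[(2S,3S)-2-[(benzyloxy)methyl]-3-hydroxy-4,4-dimethoxypentanoyl]oxazolidin-2-one
Conditions: Bu2BOTf, i-Pr2NEt, CH2Cl2, −78 → 0 °C; then 2, −78 → 0 °C; pH 7 buffer, MeOH, 30% H2O2, 0 °C
Reagents that add atoms: none
Why: Evans syn-aldol reaction: the Z-boron enolate of 5 should react through a Zimmerman–Traxler chair on the enolate face opposite the auxiliary benzyl group, which sets C8a (2S) and C8 (3S) as the syn pair the target needs, and the non-enolisable aldehyde 2 cannot self-condense.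

Step 4
Reactants: 6 aldol imide
Product: 7 (2S,3S)-2-[(benzyloxy)methyl]-3-hydroxy-N,4,4-trimethoxy-N-methylpentanamide
Conditions: MeNHOMe·HCl, AlMe3, CH2Cl2, −15 → 0 °C; aq. KNaC4H4O6
Reagents that add atoms: N,O-dimethylhydroxylamine hydrochloride, CNOC.Cl
Why: Aluminium amide transamination of the aldol imide (Weinreb amide formation), assisted by the free β-hydroxyl, should remove the auxiliary without touching the two stereocentres.

Step 5
Reactants: 7 hydroxy Weinreb amide
Product: 8 (2S,3S)-2-[(benzyloxy)methyl]-3-(TBSO)-N,4,4-trimethoxy-N-methylpentanamide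
Conditions: TBSOTf, 2,6-lutidine, CH2Cl2, −78 → 0 °C
Reagents that add atoms: tert-butyldimethylsilyl trifluoromethanesulfonate, CC(C)(C)[Si](C)(C)OS(=O)(=O)C(F)(F)F
Why: Silylation of the hindered secondary alcohol with the silyl triflate (silyl ether formation) blocks O8 so that only O1 can later cyclise onto the ynone.

Step 6
Reactants: 8 benzyl ether
Product: 9 (2S,3S)-3-(TBSO)-2-(hydroxymethyl)-N,4,4-trimethoxy-N-methylpentanamide
Conditions: H2 (1 atm), 10% Pd/C, EtOAc, 23 °C
Reagents that add atoms: none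
Why: Hydrogenolysis of the benzyl ether over Pd/C should be chemoselective because no alkene or alkyne is present yet and Weinreb amide, silyl ether and ketal are inert to it.

Step 7
Reactants: 9 hydroxy Weinreb amide
Product: 11 (3S)-3-[(1S)-1-(TBSO)-2,2-dimethoxypropyl]-2,3-dihydro-4H-pyran-4-one, via β-hydroxy ynone 10 (not isolated)
Conditions: HC≡CMgBr (3.5 equiv), THF, 0 → 23 °C; aq. NH4Cl; then DABCO (0.2 equiv), CH2Cl2, 23 °C
Reagents that add atoms: ethynylmagnesium bromide, C#C[Mg]Br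
Why: The Weinreb amide stops the ethynyl Grignard addition at the ketone (Weinreb ketone synthesis), and the β-hydroxy terminal ynone should close by amine-catalysed 6-endo oxa-Michael addition–elimination to the dihydropyranone while DABCO is too weak a base to epimerise C8a.

Step 8
Reactants: 12 (2S,3S)-2-hydroxy-3-methylpentanoic acid
Product: 13 (2S,3S)-2-hydroxy-N-methoxy-N,3-dimethylpentanamide
Conditions: MeNHOMe·HCl, EDC·HCl, HOBt, N-methylmorpholine, CH2Cl2, 0 → 23 °C
Reagents that add atoms: N,O-dimethylhydroxylamine hydrochloride, CNOC.Cl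
Why: Carbodiimide amidation of the α-hydroxy acid should give the Weinreb amide directly, and C4′ and C5′ of the target come unchanged from this chiral-pool acid.

Step 9
Reactants: 13 hydroxy Weinreb amide; 14 1,4-bis(trimethylsilyl)buta-1,3-diyne
Product: 15 (6S,7S)-6-hydroxy-7-methyl-1-(trimethylsilyl)nona-1,3-diyn-5-one
Conditions: 14 (2.6 equiv), MeLi·LiBr (2.5 equiv), THF, 23 °C; then 13, −78 → −20 °C; aq. NH4Cl
Reagents that add atoms: none
Why: Mono-desilylation of 14 with MeLi·LiBr gives the lithium diynide, which should acylate on the Weinreb amide (Weinreb ketone synthesis) after its first equivalent has deprotonated the hydroxyl.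

Step 10
Reactants: 15 α′-hydroxy diynone
Product: 16 (5R,6S,7S)-5,7-dimethyl-1-(trimethylsilyl)nona-1,3-diyne-5,6-diol
Conditions: MeMgBr (3.5 equiv), Et2O/CH2Cl2, −78 °C; aq. NH4Cl
Reagents that add atoms: methylmagnesium bromide, C[Mg]Br
Why: Chelation-controlled 1,2-addition (Cram chelate): the magnesium alkoxide of O4′ and the ketone oxygen form a five-membered chelate and methyl should be delivered from the face bearing H4′, which sets the tertiary carbinol C3′ (5R, anti-diol).

Step 11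
Reactants: 16 diynyl diol
Product: 17 (3E,5R,6S,7S)-5,7-dimethyl-1-(trimethylsilyl)non-3-en-1-yne-5,6-diol
Conditions: LiAlH4 (3 equiv), THF, 0 → 40 °C; aq. KNaC4H4O6
Reagents that add atoms: none
Why: Alkoxide-directed trans-hydroalumination of the triple bond next to the carbinol (LiAlH4 reduction of a propargylic alcohol) should give the E-alkene only and leave the distal silylalkyne.

Step 12
Reactants: 17 silyl enyne diol
Product: 18 (3E,5R,6S,7S)-5,7-dimethylnon-3-en-1-yne-5,6-diol
Conditions: K2CO3, MeOH, 23 °C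
Reagents that add atoms: none
Why: Methanolysis of the alkynyl C–Si bond under K2CO3 (protodesilylation) frees the terminal alkyne.

Step 13
Reactants: 18 enyne diol
Product: 19 (3E,5R,6S,7S)-6-(TBSO)-5,7-dimethylnon-3-en-1-yn-5-ol
Conditions: TBSOTf (1.1 equiv), 2,6-lutidine, CH2Cl2, −78 °C
Reagents that add atoms: tert-butyldimethylsilyl trifluoromethanesulfonate, CC(C)(C)[Si](C)(C)OS(=O)(=O)C(F)(F)F
Why: At −78 °C the silyl triflate should silylate the secondary hydroxyl much faster than the tertiary one (selective silyl ether formation), so O4′ is protected and the tertiary hydroxyl is carried free.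

Step 14
Reactants: 11 dihydropyranone; 19 enyne
Product: 20 (3S)-3-[(1S)-1-(TBSO)-2,2-dimethoxypropyl]-4-[(3E,5R,6S,7S)-6-(TBSO)-5-hydroxy-5,7-dimethylnon-3-en-1-yn-1-yl]-3,4-dihydro-2H-pyran-4-ol (both C4a epimers)
Conditions: 19 (1.3 equiv), n-BuLi (2.6 equiv), THF, −78 °C; CeCl3 (1.4 equiv), −78 °C; then 11, −78 → −40 °C; aq. NH4Cl
Reagents that add atoms: none
Why: The alkynylcerium reagent made from the dilithio derivative of 19 should add 1,2 to the vinylogous ester carbonyl (organocerium addition) with little enolisation, so C8a is kept, and the configuration of the new carbinol carbon is irrelevant because it becomes sp2 in step 15.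

Step 15
Reactants: 20 tertiary carbinol
Product: 21 (5S)-5-[(1S)-1-(TBSO)-2-oxopropyl]-4-[(3E,5R,6S,7S)-6-(TBSO)-5-hydroxy-5,7-dimethylnon-3-en-1-yn-1-yl]-5,6-dihydro-2H-pyran-2-ol (anomers)
Conditions: TsOH·H2O (0.1 equiv), acetone/H2O (10:1), 0 → 23 °C
Reagents that add atoms: water, O
Why: Acid should ionise the tertiary carbinol to an oxygen-stabilised allyl cation that water captures at the acetal carbon (Stork–Danheiser-type 1,3-transposition of a vinylogous ester adduct), giving the cyclic hemiacetal whose ring fixes the formyl carbon cis to C8a, while the same acid hydrolyses the dimethyl ketal to the C7 ketone.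

Step 16
Reactants: 21 lactol
Product: 24 O8/O4′-bis-TBS ether of the target, via open-chain hydroxy ynenal 22 (not isolated), via pyranylidene acetaldehyde 23 (not isolated)
Conditions: DBU (0.5 equiv), THF, 23 °C until 21 is consumed; then 2-(pentafluorophenyl)-6,7-dihydro-5H-pyrrolo[2,1-c][1,2,4]triazol-2-ium tetrafluoroborate (0.2 equiv), 40 °C, same flask
Reagents that add atoms: none
Why: Proposed new method: DBU opens lactol 21 to hydroxy ynenal 22, whose C1 alkoxide adds 1,6 to the alkyne carbon C3 (activated through C3≡C4–C4a=C5–C6=O) to close ring A in the 6-endo-dig mode and give dienal 23; the triazolylidene then adds to the C6 aldehyde, and C6 of the Breslow intermediate attacks the C7 methyl ketone to close ring B in the 6-exo-trig mode, with proton transfer and release of the carbene. The closest known reaction types are the base-mediated intramolecular oxa-Michael addition of alcohols to conjugated alkynyl carbonyl compounds and the carbene-catalysed intramolecular crossed aldehyde–ketone benzoin reaction that gives six-membered tertiary α-ketols; neither has been shown on a vinylogous formyl dienal and the two have not been run in one flask, hence the label. C7 is the only new stereocentre and is set by substrate control: the fused pyran holds the C8 silyloxy group pseudo-equatorial (trans to C1), and concerted C–C bond formation with proton transfer from the Breslow hydroxyl needs the ketone oxygen gauche to that hydroxyl, i.e. pseudo-equatorial, which places the C7 hydroxyl trans to O8 and the methyl group axial (7R). Because benzoin additions are reversible, this hydrogen-bonded equatorial α-ketol is also the expected thermodynamic product, and C8 and C8a are not touched. The step needs acyl-anion and not homoenolate reactivity of the enal, and no redox lactonisation: the carbene precursor is added only after the free C1 hydroxyl has been consumed in ring A, the N-pentafluorophenyl triazolium salt is of the type that favours benzoin pathways, and attack of C4a on C7 would give a four-membered ring. The formyl group must lie syn to C8a across C4a=C5, which is the geometry inherited from the lactol and which the push–pull dienal can regain by rotation.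

Step 17
Reactants: 24 bis-TBS ether
Product: 25 (7R,8S,8aS)-3-[(1E,3R,4S,5S)-3,4-dihydroxy-3,5-dimethylhept-1-en-1-yl]-7,8-dihydroxy-7-methyl-1,7,8,8a-tetrahydro-6H-isochromen-6-one (target)
Conditions: HF·pyridine, pyridine, THF, 0 → 23 °C
Reagents that add atoms: none
Why: Fluoride should cleave both secondary silyl ethers (desilylation) under buffered conditions that spare the α-ketol, the dienol ether and the tertiary allylic alcohol.

**Compound list**

1 | methyl 2,2-dimethoxypropanoate | COC(=O)C(C)(OC)OC | starting material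
2 | 2,2-dimethoxypropanal | O=CC(C)(OC)OC | intermediate
3 | 3-(benzyloxy)propanoic acid | OC(=O)CCOCc1ccccc1 | starting material
4 | (S)-4-benzyloxazolidin-2-one | O=C1N[C@@H](Cc2ccccc2)CO1 | starting material
5 | (S)-4-benzyl-3-[3-(benzyloxy)propanoyl]oxazolidin-2-one | O=C(CCOCc1ccccc1)N1[C@@H](Cc2ccccc2)COC1=O | intermediate
6 | (4S)-4-benzyl-3-[(2S,3S)-2-[(benzyloxy)methyl]-3-hydroxy-4,4-dimethoxypentanoyl]oxazolidin-2-one | CC(OC)(OC)[C@@H](O)[C@@H](C(=O)N1[C@@H](Cc2ccccc2)COC1=O)COCc1ccccc1 | intermediate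
7 | (2S,3S)-2-[(benzyloxy)methyl]-3-hydroxy-N,4,4-trimethoxy-N-methylpentanamide | CC(OC)(OC)[C@@H](O)[C@@H](C(=O)N(C)OC)COCc1ccccc1 | intermediate
8 | (2S,3S)-2-[(benzyloxy)methyl]-3-{[tert-butyl(dimethyl)silyl]oxy}-N,4,4-trimethoxy-N-methylpentanamide | CC(OC)(OC)[C@@H](O[Si](C)(C)C(C)(C)C)[C@@H](C(=O)N(C)OC)COCc1ccccc1 | intermediate
9 | (2S,3S)-3-{[tert-butyl(dimethyl)silyl]oxy}-2-(hydroxymethyl)-N,4,4-trimethoxy-N-methylpentanamide | CC(OC)(OC)[C@@H](O[Si](C)(C)C(C)(C)C)[C@@H](C(=O)N(C)OC)CO | intermediate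
10 | (4S,5S)-5-{[tert-butyl(dimethyl)silyl]oxy}-4-(hydroxymethyl)-6,6-dimethoxyhept-1-yn-3-one | CC(OC)(OC)[C@@H](O[Si](C)(C)C(C)(C)C)[C@@H](C(=O)C#C)CO | intermediate (not isolated)
11 | (3S)-3-[(1S)-1-{[tert-butyl(dimethyl)silyl]oxy}-2,2-dimethoxypropyl]-2,3-dihydro-4H-pyran-4-one | CC(OC)(OC)[C@@H](O[Si](C)(C)C(C)(C)C)[C@@H]1COC=CC1=O | intermediate
12 | (2S,3S)-2-hydroxy-3-methylpentanoic acid | CC[C@H](C)[C@H](O)C(O)=O | starting material
13 | (2S,3S)-2-hydroxy-N-methoxy-N,3-dimethylpentanamide | CC[C@H](C)[C@H](O)C(=O)N(C)OC | intermediate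
14 | 1,4-bis(trimethylsilyl)buta-1,3-diyne | C[Si](C)(C)C#CC#C[Si](C)(C)C | starting material
15 | (6S,7S)-6-hydroxy-7-methyl-1-(trimethylsilyl)nona-1,3-diyn-5-one | CC[C@H](C)[C@H](O)C(=O)C#CC#C[Si](C)(C)C | intermediate
16 | (5R,6S,7S)-5,7-dimethyl-1-(trimethylsilyl)nona-1,3-diyne-5,6-diol | CC[C@H](C)[C@H](O)[C@](C)(O)C#CC#C[Si](C)(C)C | intermediate
17 | (3E,5R,6S,7S)-5,7-dimethyl-1-(trimethylsilyl)non-3-en-1-yne-5,6-diol | CC[C@H](C)[C@H](O)[C@](C)(O)/C=C/C#C[Si](C)(C)C | intermediate
18 | (3E,5R,6S,7S)-5,7-dimethylnon-3-en-1-yne-5,6-diol | CC[C@H](C)[C@H](O)[C@](C)(O)/C=C/C#C | intermediate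
19 | (3E,5R,6S,7S)-6-{[tert-butyl(dimethyl)silyl]oxy}-5,7-dimethylnon-3-en-1-yn-5-ol | CC[C@H](C)[C@H](O[Si](C)(C)C(C)(C)C)[C@](C)(O)/C=C/C#C | intermediate
20 | (3S)-3-[(1S)-1-{[tert-butyl(dimethyl)silyl]oxy}-2,2-dimethoxypropyl]-4-[(3E,5R,6S,7S)-6-{[tert-butyl(dimethyl)silyl]oxy}-5-hydroxy-5,7-dimethylnon-3-en-1-yn-1-yl]-3,4-dihydro-2H-pyran-4-ol, both epimers at the carbinol carbon C4a | CC[C@H](C)[C@H](O[Si](C)(C)C(C)(C)C)[C@](C)(O)/C=C/C#CC1(O)C=COC[C@H]1[C@H](O[Si](C)(C)C(C)(C)C)C(C)(OC)OC | intermediate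
21 | (5S)-5-[(1S)-1-{[tert-butyl(dimethyl)silyl]oxy}-2-oxopropyl]-4-[(3E,5R,6S,7S)-6-{[tert-butyl(dimethyl)silyl]oxy}-5-hydroxy-5,7-dimethylnon-3-en-1-yn-1-yl]-5,6-dihydro-2H-pyran-2-ol, both anomers | CC[C@H](C)[C@H](O[Si](C)(C)C(C)(C)C)[C@](C)(O)/C=C/C#CC1=CC(O)OC[C@H]1[C@H](O[Si](C)(C)C(C)(C)C)C(C)=O | intermediate
22 | (2E,4S,5S)-5-{[tert-butyl(dimethyl)silyl]oxy}-3-[(3E,5R,6S,7S)-6-{[tert-butyl(dimethyl)silyl]oxy}-5-hydroxy-5,7-dimethylnon-3-en-1-yn-1-yl]-4-(hydroxymethyl)-6-oxohept-2-enal (open form of 21) | CC[C@H](C)[C@H](O[Si](C)(C)C(C)(C)C)[C@](C)(O)/C=C/C#C/C(=C/C=O)[C@@H](CO)[C@H](O[Si](C)(C)C(C)(C)C)C(C)=O | intermediate (not isolated)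
23 | (2E)-{(3S)-3-[(1S)-1-{[tert-butyl(dimethyl)silyl]oxy}-2-oxopropyl]-6-[(1E,3R,4S,5S)-4-{[tert-butyl(dimethyl)silyl]oxy}-3-hydroxy-3,5-dimethylhept-1-en-1-yl]-2,3-dihydro-4H-pyran-4-ylidene}acetaldehyde | CC[C@H](C)[C@H](O[Si](C)(C)C(C)(C)C)[C@](C)(O)/C=C/C1=C/C(=C/C=O)[C@@H](CO1)[C@H](O[Si](C)(C)C(C)(C)C)C(C)=O | intermediate (not isolated)
24 | (7R,8S,8aS)-8-{[tert-butyl(dimethyl)silyl]oxy}-3-[(1E,3R,4S,5S)-4-{[tert-butyl(dimethyl)silyl]oxy}-3-hydroxy-3,5-dimethylhept-1-en-1-yl]-7-hydroxy-7-methyl-1,7,8,8a-tetrahydro-6H-isochromen-6-one | CC[C@H](C)[C@H](O[Si](C)(C)C(C)(C)C)[C@](C)(O)/C=C/C1=CC2=CC(=O)[C@](C)(O)[C@@H](O[Si](C)(C)C(C)(C)C)[C@@H]2CO1 | intermediate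
25 | (7R,8S,8aS)-3-[(1E,3R,4S,5S)-3,4-dihydroxy-3,5-dimethylhept-1-en-1-yl]-7,8-dihydroxy-7-methyl-1,7,8,8a-tetrahydro-6H-isochromen-6-one | CC[C@H](C)[C@H](O)[C@](C)(O)/C=C/C1=CC2=CC(=O)[C@](C)(O)[C@@H](O)[C@@H]2CO1 | target

**Step count and risks**

Total step count: 17. Longest linear sequence: 10 steps (steps 2–7 and 14–17 from 3; the branches from 1 and from 12 are equally long).

Steps most likely to fail:

1. Step 16 (proposed new method). What may go wrong: the carbene may divert the enal into homoenolate protonation and redox esterification instead of acyl-anion chemistry; the deactivated vinylogous formyl group may add the carbene too slowly; the facial selectivity at the ketone may be poor; or DBU may epimerise C8a through the extended enolate. Fallback (known chemistry, from 21 back to 24): DBU (0.5 equiv), THF, 23 °C alone converts 21 into 23, which is isolated. SmI2 (2.5 equiv), t-BuOH, THF, −78 °C then joins C6 and C7 reductively (samarium diiodide aldehyde–ketone pinacol cyclisation; the samarium-bridged cis-diol is expected anti to the C8 silyloxy group) to give (6S,7S,8S,8aS)-8-(TBSO)-3-[(1E,3R,4S,5S)-4-(TBSO)-3-hydroxy-3,5-dimethylhept-1-en-1-yl]-7-methyl-6,7,8,8a-tetrahydro-1H-isochromene-6,7-diol F1. SO3·pyridine, DMSO, Et3N (Parikh–Doering oxidation) then oxidises only the secondary allylic C6 hydroxyl of F1 and returns to the route at 24.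

2. Step 15. What may go wrong: ionisation of the tertiary propargylic carbinol may take other courses (Meyer–Schuster rearrangement, elimination to a 2H-pyran, loss of the side-chain tertiary allylic hydroxyl) before or while the ketal hydrolyses. Fallback (from 9 back to 21; it also bypasses steps 7 and 14):
   - Weinreb amide 9 is acylated by lithio ethyl acetate (LDA, EtOAc, THF, −78 °C) to give ethyl (4S,5S)-5-(TBSO)-4-(hydroxymethyl)-6,6-dimethoxy-3-oxoheptanoate F2, which lactonises (K2CO3, MeOH) to (5S)-5-[(1S)-1-(TBSO)-2,2-dimethoxypropyl]oxane-2,4-dione F3.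
   - Tf2O, Et3N, CH2Cl2, −78 °C gives the enol triflate (3S)-3-[(1S)-1-(TBSO)-2,2-dimethoxypropyl]-6-oxo-3,6-dihydro-2H-pyran-4-yl trifluoromethanesulfonate F4.
   - Sonogashira coupling with 19 (PdCl2(PPh3)2, CuI, Et3N, THF) gives (5S)-5-[(1S)-1-(TBSO)-2,2-dimethoxypropyl]-4-[(3E,5R,6S,7S)-6-(TBSO)-5-hydroxy-5,7-dimethylnon-3-en-1-yn-1-yl]-5,6-dihydro-2H-pyran-2-one F5.
   - i-Bu2AlH, CH2Cl2, −78 °C reduces the lactone to the lactol (5S)-5-[(1S)-1-(TBSO)-2,2-dimethoxypropyl]-4-[(3E,5R,6S,7S)-6-(TBSO)-5-hydroxy-5,7-dimethylnon-3-en-1-yn-1-yl]-5,6-dihydro-2H-pyran-2-ol F6.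
   - TsOH·H2O, acetone/H2O hydrolyses the ketal of F6, a substrate that has no ionisable ring carbinol, and returns to the route at 21.

3. Step 10. What may go wrong: the magnesium alkoxide may close 5-endo onto the diynone (3(2H)-furanone formation) or chelate control may be eroded. Fallback (from 13 back to 19, with Felkin–Anh instead of chelate control):
   - TBSCl, imidazole, DMF gives (2S,3S)-2-(TBSO)-N-methoxy-N,3-dimethylpentanamide F7.
   - MeMgBr, THF, 0 °C gives (3S,4S)-3-(TBSO)-4-methylhexan-2-one F8.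
   - The lithium diynide from 14 and MeLi·LiBr adds to F8 anti to the silyloxy group (Felkin–Anh) to give (5R,6S,7S)-6-(TBSO)-5,7-dimethyl-1-(trimethylsilyl)nona-1,3-diyn-5-ol F9.
   - LiAlH4, THF gives (3E,5R,6S,7S)-6-(TBSO)-5,7-dimethyl-1-(trimethylsilyl)non-3-en-1-yn-5-ol F10.
   - K2CO3, MeOH removes the alkynyl silyl group of F10 and returns to the route at 19.

Further compounds
F1 | step 16 | (6S,7S,8S,8aS)-8-{[tert-butyl(dimethyl)silyl]oxy}-3-[(1E,3R,4S,5S)-4-{[tert-butyl(dimethyl)silyl]oxy}-3-hydroxy-3,5-dimethylhept-1-en-1-yl]-7-methyl-6,7,8,8a-tetrahydro-1H-isochromene-6,7-diol | CC[C@H](C)[C@H](O[Si](C)(C)C(C)(C)C)[C@](C)(O)/C=C/C1=CC2=C[C@H](O)[C@](C)(O)[C@@H](O[Si](C)(C)C(C)(C)C)[C@@H]2CO1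
F2 | step 15 | ethyl (4S,5S)-5-{[tert-butyl(dimethyl)silyl]oxy}-4-(hydroxymethyl)-6,6-dimethoxy-3-oxoheptanoate | CC(OC)(OC)[C@@H](O[Si](C)(C)C(C)(C)C)[C@@H](C(=O)CC(=O)OCC)CO
F3 | step 15 | (5S)-5-[(1S)-1-{[tert-butyl(dimethyl)silyl]oxy}-2,2-dimethoxypropyl]oxane-2,4-dione | CC(OC)(OC)[C@@H](O[Si](C)(C)C(C)(C)C)[C@@H]1COC(=O)CC1=O
F4 | step 15 | (3S)-3-[(1S)-1-{[tert-butyl(dimethyl)silyl]oxy}-2,2-dimethoxypropyl]-6-oxo-3,6-dihydro-2H-pyran-4-yl trifluoromethanesulfonate | CC(OC)(OC)[C@@H](O[Si](C)(C)C(C)(C)C)[C@@H]1COC(=O)C=C1OS(=O)(=O)C(F)(F)F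
F5 | step 15 | (5S)-5-[(1S)-1-{[tert-butyl(dimethyl)silyl]oxy}-2,2-dimethoxypropyl]-4-[(3E,5R,6S,7S)-6-{[tert-butyl(dimethyl)silyl]oxy}-5-hydroxy-5,7-dimethylnon-3-en-1-yn-1-yl]-5,6-dihydro-2H-pyran-2-one | CC[C@H](C)[C@H](O[Si](C)(C)C(C)(C)C)[C@](C)(O)/C=C/C#CC1=CC(=O)OC[C@H]1[C@H](O[Si](C)(C)C(C)(C)C)C(C)(OC)OC
F6 | step 15 | (5S)-5-[(1S)-1-{[tert-butyl(dimethyl)silyl]oxy}-2,2-dimethoxypropyl]-4-[(3E,5R,6S,7S)-6-{[tert-butyl(dimethyl)silyl]oxy}-5-hydroxy-5,7-dimethylnon-3-en-1-yn-1-yl]-5,6-dihydro-2H-pyran-2-ol, both anomers | CC[C@H](C)[C@H](O[Si](C)(C)C(C)(C)C)[C@](C)(O)/C=C/C#CC1=CC(O)OC[C@H]1[C@H](O[Si](C)(C)C(C)(C)C)C(C)(OC)OC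
F7 | step 10 | (2S,3S)-2-{[tert-butyl(dimethyl)silyl]oxy}-N-methoxy-N,3-dimethylpentanamide | CC[C@H](C)[C@H](O[Si](C)(C)C(C)(C)C)C(=O)N(C)OC
F8 | step 10 | (3S,4S)-3-{[tert-butyl(dimethyl)silyl]oxy}-4-methylhexan-2-one | CC[C@H](C)[C@H](O[Si](C)(C)C(C)(C)C)C(C)=O
F9 | step 10 | (5R,6S,7S)-6-{[tert-butyl(dimethyl)silyl]oxy}-5,7-dimethyl-1-(trimethylsilyl)nona-1,3-diyn-5-ol | CC[C@H](C)[C@H](O[Si](C)(C)C(C)(C)C)[C@](C)(O)C#CC#C[Si](C)(C)C
F10 | step 10 | (3E,5R,6S,7S)-6-{[tert-butyl(dimethyl)silyl]oxy}-5,7-dimethyl-1-(trimethylsilyl)non-3-en-1-yn-5-ol | CC[C@H](C)[C@H](O[Si](C)(C)C(C)(C)C)[C@](C)(O)/C=C/C#C[Si](C)(C)C
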